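**Assumption:** the target (C27H26N2O6) has no stereocentre and no configurationally stable axis. It is one achiral compound, so no step needs stereocontrol.

**Retrosynthetic overview**
1. The free 5-OH is revealed last by hydrogenolysis of a benzyl ether. Just before that, the two indole N-H are freed from Boc groups.
2. The tetramethoxybenzene core comes from a 2,5-dimethoxy-3,6-bis(indolyl)-1,4-benzoquinone by reduction and double O-methylation. Its two OMe groups come from two C-Cl bonds by addition-elimination.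
3. The key C-C disconnections are the two indole C3-quinone bonds. Each is made by an intermolecular Michael addition of an indole to a chloroquinone, followed by reoxidation. 5-Methoxyindole adds first and 5-benzyloxyindole second, which gives the unsymmetrical para pattern.
4. No ring is built. Both indoles and the six-membered core (as 2,5-dichlorobenzoquinone) are bought intact, and the core becomes aromatic in the quinone reduction.

**Route**

Step 1
Reactants: 1 2,5-dichloro-1,4-benzoquinone (1.2 equiv); 2 5-methoxy-1H-indole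
Product: 4 2,5-dichloro-3-(5-methoxy-1H-indol-3-yl)-1,4-benzoquinone, via hydroquinone adduct 3 (not isolated)
Conditions: conc. HCl (cat.), THF, rt, 16 h; then DDQ (1.1 equiv), rt, 1 h
Reagents that add atoms: none
Why: In this acid-activated Michael addition the enamine-like indole C3 attacks the unsubstituted beta-carbon of the chloroquinone, the adduct tautomerises to hydroquinone 3, DDQ dehydrogenates it to 4, a slight excess of 1 limits double addition, and no stereocentre forms.

Step 2
Reactants: 4 2,5-dichloro-3-(5-methoxy-1H-indol-3-yl)-1,4-benzoquinone; 5 5-(benzyloxy)-1H-indole (1.5 equiv)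
Product: 7 2,5-dichloro-3-[5-(benzyloxy)-1H-indol-3-yl]-6-(5-methoxy-1H-indol-3-yl)-1,4-benzoquinone, via bis-indolyl hydroquinone 6 (not isolated)
Conditions: conc. HCl (cat.), THF, rt to 40 °C, 24-48 h; then DDQ (1.2 equiv), rt, 1 h
Reagents that add atoms: none
Why: In this second intermolecular Michael addition the first indole donates only into the C1 carbonyl, so C6-H (beta to the undisturbed C4 carbonyl) is the only open and still electrophilic carbon, which fixes the para arrangement before DDQ reoxidation.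

Step 3
Reactants: 7 2,5-dichloro-3-[5-(benzyloxy)-1H-indol-3-yl]-6-(5-methoxy-1H-indol-3-yl)-1,4-benzoquinone
Product: 8 3-[5-(benzyloxy)-1H-indol-3-yl]-2,5-dimethoxy-6-(5-methoxy-1H-indol-3-yl)-1,4-benzoquinone
Conditions: NaOMe (6 equiv), dry MeOH/THF, rt to 50 °C; aq. NH4Cl work-up
Reagents that add atoms: sodium methoxide, [Na+].[O-]C
Why: Both C-Cl units are vinylogous acid chlorides and react with methoxide by addition-elimination (vinylogous acyl substitution), and excluding water stops the reaction at the dimethyl ether.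

Step 4
Reactants: 8 3-[5-(benzyloxy)-1H-indol-3-yl]-2,5-dimethoxy-6-(5-methoxy-1H-indol-3-yl)-1,4-benzoquinone
Product: 9 N,N'-di-Boc derivative of 8 (a tert-butoxycarbonyl group on each indole nitrogen)
Conditions: Boc2O (3 equiv), DMAP (0.2 equiv), MeCN/CH2Cl2, rt
Reagents that add atoms: di-tert-butyl dicarbonate, CC(C)(C)OC(=O)OC(=O)OC(C)(C)C
Why: DMAP-catalysed N-acylation (carbamate protection) caps the only two acidic N-H groups, so the later base/MeI step can alkylate only oxygen, and it makes the coming hydroquinone less prone to air oxidation.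

Step 5
Reactants: 9 N,N'-di-Boc dimethoxyquinone
Product: 10 N,N'-di-Boc 3-[5-(benzyloxy)indol-3-yl]-2,5-dimethoxy-6-(5-methoxyindol-3-yl)benzene-1,4-diol
Conditions: Na2S2O4 (5 equiv), THF/H2O, rt, Ar; extractive work-up under Ar, used at once without chromatography
Reagents that add atoms: none
Why: Dithionite reduces the quinone to the hydroquinone by a two-electron reduction and aromatises the core, while the benzyl ether, the carbamates and the aryl ethers are inert.

Step 6
Reactants: 10 N,N'-di-Boc hydroquinone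
Product: 11 N,N'-di-Boc 1-[5-(benzyloxy)indol-3-yl]-2,3,5,6-tetramethoxy-4-(5-methoxyindol-3-yl)benzene
Conditions: MeI (6 equiv), K2CO3 (6 equiv), degassed dry DMF, rt to 40 °C, Ar
Reagents that add atoms: iodomethane, CI
Why: In this double Williamson ether synthesis the two phenoxides are the only nucleophiles left and the small electrophile tolerates the flanking groups, while dry carbonate in an aprotic solvent does not cleave N-Boc.

Step 7
Reactants: 11 N,N'-di-Boc tetramethoxybenzene
Product: 12 5-(benzyloxy)-3-[2,3,5,6-tetramethoxy-4-(5-methoxy-1H-indol-3-yl)phenyl]-1H-indole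
Conditions: NaOMe (0.3 equiv), MeOH/THF, rt
Reagents that add atoms: none
Why: Base-catalysed methanolysis (acyl transfer) removes the indole carbamates because indolide is a good leaving group, and it avoids acid and tert-butyl cations near three electron-rich arenes.

Step 8
Reactants: 12 5-(benzyloxy)-3-[2,3,5,6-tetramethoxy-4-(5-methoxy-1H-indol-3-yl)phenyl]-1H-indole
Product: 13 3-[2,3,5,6-tetramethoxy-4-(5-methoxy-1H-indol-3-yl)phenyl]-1H-indol-5-ol (target CNP0244913.0)
Conditions: H2 (1 atm), 10% Pd/C, EtOAc/MeOH, rt; filter and concentrate under Ar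
Reagents that add atoms: none
Why: Catalytic hydrogenolysis cleaves only the benzylic C-O bond, leaves the methyl ethers and indole rings untouched at 1 atm, and exposes the oxidation-prone 5-hydroxyindole only in the last operation.

**Compound list**
1 | 2,5-dichloro-1,4-benzoquinone | O=C1C=C(Cl)C(=O)C=C1Cl | starting material
2 | 5-methoxy-1H-indole | COc1ccc2[nH]ccc2c1 | starting material
3 | 2,5-dichloro-3-(5-methoxy-1H-indol-3-yl)benzene-1,4-diol | COc1ccc2[nH]cc(-c3c(O)c(Cl)cc(O)c3Cl)c2c1 | intermediate (not isolated)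
4 | 2,5-dichloro-3-(5-methoxy-1H-indol-3-yl)-1,4-benzoquinone | COc1ccc2[nH]cc(C3=C(Cl)C(=O)C=C(Cl)C3=O)c2c1 | intermediate
5 | 5-(benzyloxy)-1H-indole | c1ccc(COc2ccc3[nH]ccc3c2)cc1 | starting material
6 | 2,5-dichloro-3-[5-(benzyloxy)-1H-indol-3-yl]-6-(5-methoxy-1H-indol-3-yl)benzene-1,4-diol | COc1ccc2[nH]cc(-c3c(O)c(Cl)c(-c4c[nH]c5ccc(OCc6ccccc6)cc45)c(O)c3Cl)c2c1 | intermediate (not isolated)
7 | 2,5-dichloro-3-[5-(benzyloxy)-1H-indol-3-yl]-6-(5-methoxy-1H-indol-3-yl)-1,4-benzoquinone | COc1ccc2[nH]cc(C3=C(Cl)C(=O)C(c4c[nH]c5ccc(OCc6ccccc6)cc45)=C(Cl)C3=O)c2c1 | intermediate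
8 | 3-[5-(benzyloxy)-1H-indol-3-yl]-2,5-dimethoxy-6-(5-methoxy-1H-indol-3-yl)-1,4-benzoquinone | COc1ccc2[nH]cc(C3=C(OC)C(=O)C(c4c[nH]c5ccc(OCc6ccccc6)cc45)=C(OC)C3=O)c2c1 | intermediate
9 | N,N'-di-Boc derivative of 8 | COc1ccc2n(C(=O)OC(C)(C)C)cc(C3=C(OC)C(=O)C(c4cn(C(=O)OC(C)(C)C)c5ccc(OCc6ccccc6)cc45)=C(OC)C3=O)c2c1 | intermediate
10 | N,N'-di-Boc 3-[5-(benzyloxy)indol-3-yl]-2,5-dimethoxy-6-(5-methoxyindol-3-yl)benzene-1,4-diol | COc1ccc2n(C(=O)OC(C)(C)C)cc(-c3c(OC)c(O)c(-c4cn(C(=O)OC(C)(C)C)c5ccc(OCc6ccccc6)cc45)c(OC)c3O)c2c1 | intermediate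
11 | N,N'-di-Boc 1-[5-(benzyloxy)indol-3-yl]-2,3,5,6-tetramethoxy-4-(5-methoxyindol-3-yl)benzene | COc1ccc2n(C(=O)OC(C)(C)C)cc(-c3c(OC)c(OC)c(-c4cn(C(=O)OC(C)(C)C)c5ccc(OCc6ccccc6)cc45)c(OC)c3OC)c2c1 | intermediate
12 | 5-(benzyloxy)-3-[2,3,5,6-tetramethoxy-4-(5-methoxy-1H-indol-3-yl)phenyl]-1H-indole | COc1ccc2[nH]cc(-c3c(OC)c(OC)c(-c4c[nH]c5ccc(OCc6ccccc6)cc45)c(OC)c3OC)c2c1 | intermediate
13 | 3-[2,3,5,6-tetramethoxy-4-(5-methoxy-1H-indol-3-yl)phenyl]-1H-indol-5-ol | COc1ccc2[nH]cc(-c3c(OC)c(OC)c(-c4c[nH]c5ccc(O)cc45)c(OC)c3OC)c2c1 | target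

**Total step count:** 8. **Longest linear sequence:** 8 steps (from 1 and 2 to 13).

**Three steps most likely to fail**

Step 2 is the first risk. Quinone 4 is already deactivated by one donor indole, and 5 can oligomerise in acid before it adds. The fallback replaces the acid/oxidant sequence with base-promoted addition-elimination on a perhalogenated quinone, which needs neither acid nor oxidant. It sets out from 2. Compound 2, tetrabromo-1,4-benzoquinone (bromanil, O=C1C(Br)=C(Br)C(=O)C(Br)=C1Br) and Cs2CO3 in MeCN give 2,3,5-tribromo-6-(5-methoxy-1H-indol-3-yl)-1,4-benzoquinone F1. Compound 5 and Cs2CO3 then displace the bromide para to the first indole, for the same electronic reason as in step 2. This gives 2,5-dibromo-3-[5-(benzyloxy)-1H-indol-3-yl]-6-(5-methoxy-1H-indol-3-yl)-1,4-benzoquinone F2. NaOMe in MeOH/THF exchanges the two remaining bromides, and the sequence comes back to the route at 8.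

Step 3 is the second risk. Traces of water give unreactive hydroxyquinone anions, and the exchange may stall after one chloride. The fallback drives the reaction all the way to the diacid-like quinone and then re-methylates it. It sets out from 7. Aqueous NaOH in refluxing MeOH followed by acidification gives 3-[5-(benzyloxy)-1H-indol-3-yl]-2,5-dihydroxy-6-(5-methoxy-1H-indol-3-yl)-1,4-benzoquinone F3. Its two vinylogous-acid OH groups are methylated with TMSCHN2 in toluene/MeOH at 0 °C. The indole N-H groups are far too weakly acidic to react. The sequence comes back to the route at 8.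

Step 6 is the third risk. The hydroquinone can reoxidise in air under base, a phenoxide can take up a Boc group, or the reaction can stop at the mono-ether. The fallback is protecting-group-free and uses a neutral methylating agent. It sets out from 8. Na2S2O4 in THF/H2O under Ar gives 3-[5-(benzyloxy)-1H-indol-3-yl]-2,5-dimethoxy-6-(5-methoxy-1H-indol-3-yl)benzene-1,4-diol F4. This is O-methylated directly with TMSCHN2 and iPr2NEt in MeCN/MeOH, conditions under which only phenolic OH is acidic enough to react. The sequence comes back to the route at 12, so steps 4 to 7 are bypassed.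

**Further compounds**
F1 | step 2 | 2,3,5-tribromo-6-(5-methoxy-1H-indol-3-yl)-1,4-benzoquinone | COc1ccc2[nH]cc(C3=C(Br)C(=O)C(Br)=C(Br)C3=O)c2c1
F2 | step 2 | 2,5-dibromo-3-[5-(benzyloxy)-1H-indol-3-yl]-6-(5-methoxy-1H-indol-3-yl)-1,4-benzoquinone | COc1ccc2[nH]cc(C3=C(Br)C(=O)C(c4c[nH]c5ccc(OCc6ccccc6)cc45)=C(Br)C3=O)c2c1
F3 | step 3 | 3-[5-(benzyloxy)-1H-indol-3-yl]-2,5-dihydroxy-6-(5-methoxy-1H-indol-3-yl)-1,4-benzoquinone | COc1ccc2[nH]cc(C3=C(O)C(=O)C(c4c[nH]c5ccc(OCc6ccccc6)cc45)=C(O)C3=O)c2c1
F4 | step 6 | 3-[5-(benzyloxy)-1H-indol-3-yl]-2,5-dimethoxy-6-(5-methoxy-1H-indol-3-yl)benzene-1,4-diol | COc1ccc2[nH]cc(-c3c(OC)c(O)c(-c4c[nH]c5ccc(OCc6ccccc6)cc45)c(OC)c3O)c2c1
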